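## The problem

Target 27 (CNP0301161.1) is an eremophilane. It is a decalin with ring A = C1–C5 plus C10 and ring B = C5–C10, a methyl group C15 on C4, a methyl group C14 on the ring-fusion carbon C5 and a C3 unit (C11–C13) on C7. (In the naphthalene names used for 11–17, locants 1, 2, 4a, 5, 6, 7, 8, 8a are eremophilane C4, C3, C10, C9, C8, C7, C6, C5.)

The ring fusion is trans, C8 is a ketone, C7 carries an isopropenyl group, and the hydroxyl groups on C3 and C9 are acylated by angelic acid and by (E)-3-methylpent-2-enoic acid. The six stereocentres are 3R,4R,5R,7S,9S,10R. With the C14 methyl taken as β (axial on both rings), every other substituent is the equatorial one: 3α-O, 4β-Me, 7α-isopropenyl, 9α-O.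

C5 is quaternary and cannot be corrected once made, so it must be set absolutely; the other five can then be controlled from it. C4, C7, C9 and C10 each lie next to a carbonyl group (or at the β-carbon of an enone) at some stage. C3 is special: axial delivery of hydride to a C3 ketone is blocked by the syn-axial C14 methyl, so hydride reagents would give the wrong, axial alcohol, and the equatorial 3α-oxygen calls for a reduction under thermodynamic control.

The fragile groups are the two enoate esters, the β,γ-unsaturated ketone and the α-acyloxy ketone. The esters will not survive dissolving metal or enolate chemistry, and the Z-angelate isomerises easily. The isopropenyl double bond tends to move into conjugation with C8. The C8/C9 acyloxy ketone is base-sensitive.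

The feature that opens the route is in ring B. C5 is a methyl-bearing quaternary carbon para to the C8 carbonyl, so ring B is a reduced 4-methylphenol alkylated at its para carbon. The alkylating carbon, C4, carries a methyl group and sits next to the C3 oxygen, as the carbenoid carbon of an α-diazoketone does.

## Retrosynthesis

**Ester C–O bonds.** The acyl groups are removed first: 27 goes back to hydroxy ester 24 and angelic acid 25, and 24 to silyl ether 21 and acid 22. Both enoates are incompatible with every reductive or basic step before them, so they must come last. The angelate goes on at the very end because it is the more easily isomerised. The forward steps must tell the two hydroxyl groups apart, which is done by the order in which they are uncovered (C9 free, C3 silylated in 21).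

**C9–O bond.** 21 is cut to the silyl enol ether 19. Oxidising a regiodefined C8–C9 enolate is preferred to enolising a C8 ketone, which would have to choose between C7 and C9. The precursor loses one stereocentre and one oxygen. The forward reaction must bring oxygen to the α face of C9 and spare the isopropenyl group.

**C10–H and C3–H bonds.** 19 is traced to the enedione 17. One dissolving-metal operation is asked to do three things: reduce the C9=C10 enone with axial protonation at C10 (trans fusion), leave the C8–C9 enolate for trapping, and reduce the C3 ketone to the equatorial alkoxide. This replaces a separate hydride reduction at C3, which would give the axial epimer. The precursor has two stereocentres fewer.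

**C7–C11 bond.** 17 comes from ketal 16 by hydrolysis, and 16 from ketal enone 13 and 2-bromopropene 14. The cut is made at the enone stage because C7 is then the only kinetically accessible α-carbon of C8, provided the C3 ketone is masked. The forward reaction is a palladium-catalysed α-alkenylation that must keep the new double bond out of conjugation; C7 is then equilibrated to the equatorial epimer.

**Ketal and C6–C7 saturation.** 13 is the C3 ketal of enedione 12, and 12 is the dihydro derivative of dienone 11. Selective hydrogenation of the disubstituted alkene of a cross-conjugated dienone is reliable, and it removes the dienone before any acid or base is used.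

**C4–C5 bond (key cut).** 11 is opened between C4 and C5 to the achiral phenolic diazoketone 10. This single cut removes ring A, the quaternary centre and both methyl-bearing stereocentres. The neighbouring cuts (C5–C10, C5–C6) would leave the quaternary centre to be made by enolate alkylation with no handle for absolute control. The forward reaction must be para-selective, enantioselective at C5 and free of carbenoid hydride shift.

**Diazoketone and side chain.** 10 is the deacetylated form of 9. 9 arises from acid 5 (through chloride 7) and diazoethane 8, generated from nitrosourea 6. 5 comes by acetylation of 4, 4 by hydrogenation of cinnamic acid 3, and 3 by Heck coupling of bromophenol 1 with acrylic acid 2. All of these are standard C–C and C–O constructions on commercial materials.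

## Roads not taken

**Alternative 1: anionic oxy-Cope.** Ring B is cut at C5–C6. The cis-decalin A2 is seen as the product of an anionic oxy-Cope rearrangement of the bicyclo[2.2.2]octenol A1. Forward, the potassium alkoxide of A1 (KH, 18-crown-6) rearranges through a transition state held by the bicycle: C5–C6 forms, the bond from the carbinol carbon to the bridgehead breaks, and the quaternary C5 and C10 appear with fixed relative configuration.
- Merits: the reaction class is well established. A2 already carries the C8 ketone, a C9 oxygen (as a ketal) and a C3 oxygen (as an enol ether). In both respects it is better than the chosen plan, which has to hydroxylate C9 and rests on an untested key step.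
- Weak points: A2 is cis-fused and 27 is trans. C10 is not next to a free carbonyl, so inversion needs unmasking of C9, equilibration and then an exchange of oxidation level between C8 and C9. The cycloaddition that makes A1 gives a racemate. C3, C4 and the isopropenyl group remain to be set as in the chosen route.
- Balance: the chosen plan sets against this a catalyst-controlled C5 from an achiral arene and a trans fusion obtained directly by dissolving metal.

**Alternative 2: terpene cyclase.** The skeleton is cut at C6–C7 and C5–C10, with C14 returned to C10, back to farnesyl diphosphate A3. Forward, aristolochene synthase converts A3 into aristolochene A4 in one step.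
- Merits: this is unbeatable in step economy for the carbon framework. It delivers C4, C5 and C7, including the isopropenyl group, in the configuration needed. The chosen plan needs seven steps to reach a comparable bicycle and must add C11–C13 separately.
- Weak points: A4 has no oxygen. C8 and C9 could be reached from the C9=C10 alkene, though in competition with the isopropenyl alkene. C3 is an unactivated methylene far from any functional group, with no chemical basis for selecting it over C1, C2 or C6. The enzyme, the diphosphate and a volatile hydrocarbon also have to be handled.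
- Balance: the chosen plan brings the C3 and C8 oxygens in with the diazoketone carbonyl and the phenol oxygen.

**Alternative 3: ketyl–olefin closure.** Ring A is cut at C3–C4. The aldehyde vinyl sulfone A5 would be closed with SmI2 (divalent samarium) by 6-exo addition of the C3 ketyl to the vinyl sulfone, giving the trans-decalin A6.
- Merits: the reaction type is well precedented. It sets the 3α-hydroxyl and C4 together in the trans relation, which the chosen plan achieves only through a ketal detour and a thermodynamic reduction. The C8 and C9 oxygens arrive differently protected, so the esters can be installed without the silyl-ether bookkeeping of the chosen route.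
- Weak points: the burden moves to A5, a cyclohexane with five stereocentres including the quaternary C5, for which the cut offers no help. The sulfone has to be removed, and three protecting groups and a late C8 oxidation must be managed.
- Balance: the chosen plan sets against this a far shorter approach to C5 and ring A, at the price of a key step without direct precedent.

Key step: step 6

Assumption: the sense of induction of the copper–bis(oxazoline) catalyst in step 6 cannot be predicted safely; the enantiomer of the ligand that leads to 11 is fixed in a first screen, and the route is written for it.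

## Route

Step 1
Reactants: 1 3-bromo-4-methylphenol; 2 acrylic acid
Product: 3 (2E)-3-(5-hydroxy-2-methylphenyl)prop-2-enoic acid
Conditions: Pd(OAc)2 (2 mol %), P(o-tol)3 (6 mol %), Et3N (3 equiv), MeCN, 100 °C; aq. HCl work-up
Reagents that add atoms: none
Why: Heck reaction: the aryl bromide adds to zerovalent palladium formed in situ from Pd(OAc)2 (divalent palladium), acrylic acid inserts and β-hydride elimination gives the E acid. Bromophenols couple unprotected when a triarylphosphine is present.

Step 2
Reactants: 3 (2E)-3-(5-hydroxy-2-methylphenyl)prop-2-enoic acid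
Product: 4 3-(5-hydroxy-2-methylphenyl)propanoic acid
Conditions: H2 (1 atm), Pd/C (10 %), MeOH, rt
Reagents that add atoms: none
Why: Heterogeneous hydrogenation of the cinnamic double bond; the arene and the phenol are inert at one atmosphere.

Step 3
Reactants: 4 3-(5-hydroxy-2-methylphenyl)propanoic acid
Product: 5 3-[5-(acetyloxy)-2-methylphenyl]propanoic acid
Conditions: Ac2O (2.5 equiv), pyridine, rt; then H2O
Reagents that add atoms: acetic anhydride CC(=O)OC(C)=O
Why: O-Acetylation masks the phenol so that the acid chloride can be made; any mixed anhydride at the carboxyl group is hydrolysed on aqueous work-up.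

Step 4
Reactants: 5 3-[5-(acetyloxy)-2-methylphenyl]propanoic acid; 6 N-ethyl-N-nitrosourea
Product: 9 3-(4-diazo-3-oxopentyl)-4-methylphenyl acetate, via 3-[5-(acetyloxy)-2-methylphenyl]propanoyl chloride 7 (not isolated), via diazoethane 8 (not isolated)
Conditions: (COCl)2, DMF (cat.), CH2Cl2, 0 °C → rt, evaporate; then CH3CHN2 (3 equiv, from 6, aq. KOH, Et2O, 0 °C), Et2O, −20 → 0 °C
Reagents that add atoms: none
Why: Acid chloride formation followed by acylation of a diazoalkane (first stage of an Arndt–Eistert sequence). A second equivalent of diazoethane takes up the HCl, and the aryl acetate does not react.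

Step 5
Reactants: 9 3-(4-diazo-3-oxopentyl)-4-methylphenyl acetate
Product: 10 2-diazo-5-(5-hydroxy-2-methylphenyl)pentan-3-one
Conditions: NH3 (7 M in MeOH), 0 °C → rt
Reagents that add atoms: none
Why: Ammonolysis of the activated aryl acetate. The α-diazoketone is stable to amines and, in the cold, to the free phenol.

Step 6
Reactants: 10 2-diazo-5-(5-hydroxy-2-methylphenyl)pentan-3-one
Product: 11 (1R,8aR)-1,8a-dimethyl-3,4-dihydronaphthalene-2,6(1H,8aH)-dione
Conditions: Cu(MeCN)4PF6 (5 mol %), 2,2′-(propane-2,2-diyl)bis(4-tert-butyl-4,5-dihydro-1,3-oxazole) (6 mol %, the enantiomer that delivers (1R,8aR)-11), CH2Cl2, 4 Å MS, 0 °C → rt, 10 added over 6 h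
Reagents that add atoms: none
Why: Proposed new method: loss of N2 from 10 at monovalent copper gives an electrophilic copper carbenoid at C4, which is attacked by the arene carbon para to the hydroxyl group (C5); the zwitterion formed, a copper enolate joined to an O-protonated dienone, collapses by proton transfer from the phenolic oxygen to the enolate and releases the catalyst. The closest known reaction types are the racemic acid- or metal-promoted para-alkylative dearomatisation of phenols by tethered diazoketones and the catalytic asymmetric carbenoid dearomatisation of phenols and naphthols; an enantioselective closure of a secondary diazoketone onto the para carbon of a 4-methylphenol has not been shown. Ring A closes in the six-membered mode through the arene carbon ortho to the tether (6-endo with respect to the C5–C10 arene bond, which ends inside ring A), not in the five-membered spiro mode at C10. C5 is set by the face of the arene that the chiral bis(oxazoline)–copper carbenoid approaches, the only source of asymmetry because 10 is achiral. C4 is set when the enol(ate) is protonated, which should occur from the face away from the C5 methyl and place the two methyl groups cis. The step needs para attack (C5) over ortho attack (C9), and ring closure over 1,2-hydride shift, arene cyclopropanation and intermolecular O–H insertion: the hydroxyl group makes C5 the most nucleophilic carbon and lets the intermediate lose a proton, the C5 methyl blocks rearomatisation, copper at or below room temperature is much less prone to hydride shift than Rh2(OAc)4 (divalent rhodium), and slow addition keeps the phenol concentration low.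

Step 7
Reactants: 11 (1R,8aR)-1,8a-dimethyl-3,4-dihydronaphthalene-2,6(1H,8aH)-dione
Product: 12 (1R,8aR)-1,8a-dimethyl-3,4,8,8a-tetrahydronaphthalene-2,6(1H,7H)-dione
Conditions: H2 (1 atm), RhCl(PPh3)3 (5 mol %), toluene, rt
Reagents that add atoms: none
Why: Homogeneous hydrogenation with the monovalent rhodium complex is selective for the less substituted alkene of a cross-conjugated cyclohexadienone. The disubstituted C6=C7 bond is reduced; the trisubstituted C9=C10 bond, both ketones and the enolisable C4 centre are left alone in the neutral medium.

Step 8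
Reactants: 12 (1R,8aR)-1,8a-dimethyl-3,4,8,8a-tetrahydronaphthalene-2,6(1H,7H)-dione
Product: 13 (1′R,8a′R)-1′,8a′-dimethyl-3′,4′,8′,8a′-tetrahydro-1′H-spiro[1,3-dioxolane-2,2′-naphthalen]-6′(7′H)-one
Conditions: (Me3SiOCH2)2 (1.5 equiv), Me3SiOTf (5 mol %), CH2Cl2, −78 → −40 °C; pyridine quench
Reagents that add atoms: 1,2-bis(trimethylsilyloxy)ethane C[Si](C)(C)OCCO[Si](C)(C)C
Why: Silyl triflate-catalysed ketalisation converts saturated ketones at low temperature while conjugated enones do not react. Masking C3 leaves C8 as the only carbonyl that can form an enolate in step 9, and the cold aprotic medium should not epimerise C4.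

Step 9
Reactants: 13 (1′R,8a′R)-1′,8a′-dimethyl-3′,4′,8′,8a′-tetrahydro-1′H-spiro[1,3-dioxolane-2,2′-naphthalen]-6′(7′H)-one; 14 2-bromopropene
Product: 16 (1′R,7′S,8a′R)-1′,8a′-dimethyl-7′-(prop-1-en-2-yl)-3′,4′,8′,8a′-tetrahydro-1′H-spiro[1,3-dioxolane-2,2′-naphthalen]-6′(7′H)-one, via lithium cross-conjugated dienolate 15 (not isolated)
Conditions: LiN(SiMe3)2 (2.2 equiv), THF, −78 °C; Pd2(dba)3 (2.5 mol %), P(t-Bu)3 (10 mol %), 14 (1.5 equiv), −78 °C → rt; AcOH, −78 °C; then DBU (10 mol %), CH2Cl2, 0 °C
Reagents that add atoms: none
Why: Palladium-catalysed α-alkenylation of a ketone enolate: kinetic deprotonation at C7 gives dienolate 15, which couples with the alkenylpalladium bromide formed from 14 and zerovalent palladium; excess base keeps all ketone as enolate, so no equilibration to the extended dienolate through C1 should occur. C7 is epimerisable, and brief amidine equilibration should bring it to the pseudo-equatorial isopropenyl epimer trans to the C14 methyl (7S), which avoids a syn-axial contact with C14.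

Step 10
Reactants: 16 (1′R,7′S,8a′R)-1′,8a′-dimethyl-7′-(prop-1-en-2-yl)-3′,4′,8′,8a′-tetrahydro-1′H-spiro[1,3-dioxolane-2,2′-naphthalen]-6′(7′H)-one
Product: 17 (1R,7S,8aR)-1,8a-dimethyl-7-(prop-1-en-2-yl)-3,4,8,8a-tetrahydronaphthalene-2,6(1H,7H)-dione
Conditions: PPTS (0.2 equiv), acetone/H2O (10:1), 40 °C
Reagents that add atoms: water O
Why: Acid-catalysed hydrolysis of the dioxolane. The weak acid is chosen so that the β,γ-unsaturated ketone stays out of conjugation and C4 and C7 are not enolised.

Step 11
Reactants: 17 (1R,7S,8aR)-1,8a-dimethyl-7-(prop-1-en-2-yl)-3,4,8,8a-tetrahydronaphthalene-2,6(1H,7H)-dione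
Product: 19 (3R,4R,5S,7S,10S)-3,8-bis(trimethylsilyloxy)eremophila-8,11-diene, via dilithium 3-alkoxide 8-enolate 18 (not isolated)
Conditions: Li (8 equiv), NH3/THF, t-BuOH (3 equiv), −78 → −33 °C (17 added to the metal solution); isoprene; evaporate NH3; Me3SiCl, Et3N, THF, −78 → 0 °C
Reagents that add atoms: chlorotrimethylsilane C[Si](C)(C)Cl
Why: Dissolving-metal reduction: the enone takes two electrons, C10 is protonated axially from the face opposite the C14 methyl (trans fusion, 10α-H) and the C8–C9 lithium enolate is left regiodefined. Under the same conditions the C3 ketone is reduced through its ketyl to the more stable equatorial 3α-alkoxide, the outcome known for 4,5-dimethyl-3-ketones with an axial C5 methyl and opposite to that of hydride reagents. The isolated isopropenyl group is not reduced, and silylation traps both oxygens.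

Step 12
Reactants: 19 (3R,4R,5S,7S,10S)-3,8-bis(trimethylsilyloxy)eremophila-8,11-diene
Product: 21 (3R,4R,5R,7S,9S,10R)-9-hydroxy-3-(trimethylsilyloxy)eremophil-11-en-8-one, via lithium 8-enolate 20 (not isolated)
Conditions: MeLi (1.1 equiv), THF, 0 °C → rt; 2-(phenylsulfonyl)-3-phenyloxaziridine (1.3 equiv), −78 °C; aq. NH4Cl
Reagents that add atoms: 2-(phenylsulfonyl)-3-phenyloxaziridine O=S(=O)(c1ccccc1)N1OC1c1ccccc1
Why: MeLi cleaves the Si–O bond of the silyl enol ether, not of the alkyl silyl ether, and regenerates the C8–C9 enolate, which is hydroxylated by the N-sulfonyloxaziridine (enolate oxidation). The oxidant should enter at C9 from the α face, away from the syn-axial C14 methyl, giving the equatorial 9α-alcohol (9S); it does not epoxidise the isopropenyl group.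

Step 13
Reactants: 21 (3R,4R,5R,7S,9S,10R)-9-hydroxy-3-(trimethylsilyloxy)eremophil-11-en-8-one; 22 (2E)-3-methylpent-2-enoic acid
Product: 24 (3R,4R,5R,7S,9S,10R)-3-hydroxy-8-oxoeremophil-11-en-9-yl (2E)-3-methylpent-2-enoate, via 9-ester 3-trimethylsilyl ether 23 (not isolated)
Conditions: 22 (1.5 equiv), EDC·HCl, DMAP, CH2Cl2, 0 °C → rt; then 1 M HCl, THF, 0 °C
Reagents that add atoms: none
Why: Carbodiimide/DMAP (Steglich) esterification of the only free hydroxyl group, with the E geometry of the acid retained. Dilute acid then removes the trimethylsilyl ether, so the two hydroxyl groups are distinguished by the order in which they are uncovered.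

Step 14
Reactants: 24 (3R,4R,5R,7S,9S,10R)-3-hydroxy-8-oxoeremophil-11-en-9-yl (2E)-3-methylpent-2-enoate; 25 angelic acid
Product: 27 (3R,4R,5R,7S,9S,10R)-3-[(2Z)-2-methylbut-2-enoyloxy]-8-oxoeremophil-11-en-9-yl (2E)-3-methylpent-2-enoate, via angelic 2,4,6-trichlorobenzoic anhydride 26 (not isolated)
Conditions: 25 (3 equiv), 2,4,6-trichlorobenzoyl chloride, Et3N, toluene, rt; then 24, 75 °C
Reagents that add atoms: none
Why: Mixed-anhydride (Yamaguchi) esterification run without a nucleophilic catalyst, the usual way to acylate with angelic acid without Z to E isomerisation. The equatorial 3α-hydroxyl group is acylated and no stereocentre is touched.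

## Compound list

1 | 3-bromo-4-methylphenol | Cc1ccc(O)cc1Br | starting material
2 | acrylic acid | C=CC(=O)O | starting material
3 | (2E)-3-(5-hydroxy-2-methylphenyl)prop-2-enoic acid | Cc1ccc(O)cc1/C=C/C(=O)O | intermediate
4 | 3-(5-hydroxy-2-methylphenyl)propanoic acid | Cc1ccc(O)cc1CCC(=O)O | intermediate
5 | 3-[5-(acetyloxy)-2-methylphenyl]propanoic acid | CC(=O)Oc1ccc(C)c(CCC(=O)O)c1 | intermediate
6 | N-ethyl-N-nitrosourea | CCN(N=O)C(N)=O | starting material
7 | 3-[5-(acetyloxy)-2-methylphenyl]propanoyl chloride | CC(=O)Oc1ccc(C)c(CCC(=O)Cl)c1 | intermediate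
8 | diazoethane | CC=[N+]=[N-] | intermediate
9 | 3-(4-diazo-3-oxopentyl)-4-methylphenyl acetate | CC(=[N+]=[N-])C(=O)CCc1cc(OC(C)=O)ccc1C | intermediate
10 | 2-diazo-5-(5-hydroxy-2-methylphenyl)pentan-3-one | CC(=[N+]=[N-])C(=O)CCc1cc(O)ccc1C | intermediate
11 | (1R,8aR)-1,8a-dimethyl-3,4-dihydronaphthalene-2,6(1H,8aH)-dione (methyl groups cis) | C1=C[C@]2(C)[C@@H](C)C(=O)CCC2=CC1=O | intermediate
12 | (1R,8aR)-1,8a-dimethyl-3,4,8,8a-tetrahydronaphthalene-2,6(1H,7H)-dione | C1C[C@]2(C)[C@@H](C)C(=O)CCC2=CC1=O | intermediate
13 | (1′R,8a′R)-1′,8a′-dimethyl-3′,4′,8′,8a′-tetrahydro-1′H-spiro[1,3-dioxolane-2,2′-naphthalen]-6′(7′H)-one (C3 ethylene ketal of 12) | C1C[C@]2(C)[C@@H](C)C3(OCCO3)CCC2=CC1=O | intermediate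
14 | 2-bromopropene | C=C(C)Br | starting material
15 | lithium C7–C8 dienolate of 13 (C9=C10 retained) | [Li+].[O-]C1=CC[C@]2(C)[C@@H](C)C3(OCCO3)CCC2=C1 | intermediate
16 | (1′R,7′S,8a′R)-1′,8a′-dimethyl-7′-(prop-1-en-2-yl)-3′,4′,8′,8a′-tetrahydro-1′H-spiro[1,3-dioxolane-2,2′-naphthalen]-6′(7′H)-one | C=C(C)[C@@H]1C[C@]2(C)[C@@H](C)C3(OCCO3)CCC2=CC1=O | intermediate
17 | (1R,7S,8aR)-1,8a-dimethyl-7-(prop-1-en-2-yl)-3,4,8,8a-tetrahydronaphthalene-2,6(1H,7H)-dione | C=C(C)[C@@H]1C[C@]2(C)[C@@H](C)C(=O)CCC2=CC1=O | intermediate
18 | dilithium (3R,4R,5S,7S,10S)-eremophila-8,11-diene-3,8-diolate | [Li+].[Li+].C=C(C)[C@@H]1C[C@]2(C)[C@@H](C)[C@H]([O-])CC[C@H]2C=C1[O-] | intermediate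
19 | (3R,4R,5S,7S,10S)-3,8-bis(trimethylsilyloxy)eremophila-8,11-diene (3α-OSiMe3, 10α-H) | C=C(C)[C@@H]1C[C@]2(C)[C@@H](C)[C@H](O[Si](C)(C)C)CC[C@H]2C=C1O[Si](C)(C)C | intermediate
20 | lithium (3R,4R,5S,7S,10S)-3-(trimethylsilyloxy)eremophila-8,11-dien-8-olate | [Li+].C=C(C)[C@@H]1C[C@]2(C)[C@@H](C)[C@H](O[Si](C)(C)C)CC[C@H]2C=C1[O-] | intermediate
21 | (3R,4R,5R,7S,9S,10R)-9-hydroxy-3-(trimethylsilyloxy)eremophil-11-en-8-one (9α-OH) | C=C(C)[C@@H]1C[C@]2(C)[C@@H](C)[C@H](O[Si](C)(C)C)CC[C@H]2[C@H](O)C1=O | intermediate
22 | (2E)-3-methylpent-2-enoic acid | CC/C(C)=C/C(=O)O | starting material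
23 | (3R,4R,5R,7S,9S,10R)-8-oxo-3-(trimethylsilyloxy)eremophil-11-en-9-yl (2E)-3-methylpent-2-enoate | C=C(C)[C@@H]1C[C@]2(C)[C@@H](C)[C@H](O[Si](C)(C)C)CC[C@H]2[C@H](OC(=O)/C=C(\C)CC)C1=O | intermediate
24 | (3R,4R,5R,7S,9S,10R)-3-hydroxy-8-oxoeremophil-11-en-9-yl (2E)-3-methylpent-2-enoate | C=C(C)[C@@H]1C[C@]2(C)[C@@H](C)[C@H](O)CC[C@H]2[C@H](OC(=O)/C=C(\C)CC)C1=O | intermediate
25 | angelic acid, (2Z)-2-methylbut-2-enoic acid | C/C=C(/C)C(=O)O | starting material
26 | (2Z)-2-methylbut-2-enoic 2,4,6-trichlorobenzoic anhydride | C/C=C(/C)C(=O)OC(=O)c1c(Cl)cc(Cl)cc1Cl | intermediate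
27 | (3R,4R,5R,7S,9S,10R)-3-[(2Z)-2-methylbut-2-enoyloxy]-8-oxoeremophil-11-en-9-yl (2E)-3-methylpent-2-enoate (CNP0301161.1) | C=C(C)[C@@H]1C[C@]2(C)[C@@H](C)[C@H](OC(=O)/C(C)=C\C)CC[C@H]2[C@H](OC(=O)/C=C(\C)CC)C1=O | target

## Step count and least certain steps

Total: 14 steps. Longest linear sequence: 14 steps (1 → 27); 2, 6, 14, 22 and 25 are bought.

**Step 6 (key step).** The most likely failure is loss of chemoselectivity of the carbenoid: 1,2-hydride shift to the vinyl ketone, attack at C9 followed by rearomatisation to a 2-tetralone, cyclopropanation of the arene, or insertion into the O–H bond of a second molecule. If closure is clean, face selection at C5 may still be poor, because the bond forms four atoms away from the metal. Fallback by known chemistry: starting from 10, the diazo carbon is protonated with CF3CO2H or BF3·OEt2 in CH2Cl2/MeNO2 at −20 °C and the diazonium ion is displaced by the para carbon of the phenol. This should give racemic cis-1,8a-dimethyl-3,4-dihydronaphthalene-2,6(1H,8aH)-dione F1. Preparative chromatography on a chiral stationary phase separates the unwanted (1S,8aS)-1,8a-dimethyl-3,4-dihydronaphthalene-2,6(1H,8aH)-dione F2 and returns to the route at 11.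

**Step 9.** Three things may go wrong: scrambling of the enolate by proton transfer to the extended dienolate (coupling at C9 or C1), double alkenylation, and migration of the new double bond into conjugation during the base equilibration of C7. Fallback: starting from 13, the kinetic enolate (LiN(i-Pr)2, THF, −78 °C) is added to acetone, which should enter from the α face, to give (1′R,7′S,8a′R)-7′-(2-hydroxypropan-2-yl)-1′,8a′-dimethyl-3′,4′,8′,8a′-tetrahydro-1′H-spiro[1,3-dioxolane-2,2′-naphthalen]-6′(7′H)-one F3. Dehydration towards the methyl groups (SOCl2, pyridine, −30 °C), with removal of the conjugated isopropylidene isomer, rejoins the route at 16.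

**Step 11.** The C3 ketone may be reduced incompletely, the acidic C7–H may be removed by LiNH2 before electron transfer, or the regiodefined enolate may be lost by proton exchange while ammonia is removed. Fallback: starting from 17, the same reduction is quenched with NH4Cl to give (3R,4R,5S,7S,10S)-3-hydroxyeremophil-11-en-8-one F4. Kinetic deprotonation at the C9 methylene (LiN(i-Pr)2, 2.2 equiv, THF, −78 °C) in the presence of Me3SiCl then silylates both oxygens and returns to 19.

**Step 14.** The angelate may isomerise to the tiglate on the activated acyl group, or the isopropenyl double bond may migrate during prolonged heating with amine. Fallback: starting from 24, esterification with 2-[bis(2,2,2-trifluoroethoxy)phosphoryl]propanoic acid (EDC·HCl, DMAP) gives (3R,4R,5R,7S,9S,10R)-3-{2-[bis(2,2,2-trifluoroethoxy)phosphoryl]propanoyloxy}-8-oxoeremophil-11-en-9-yl (2E)-3-methylpent-2-enoate F5. A Z-selective Still–Gennari olefination with acetaldehyde (KN(SiMe3)2, 18-crown-6, THF, −78 °C) then builds the angelate on the molecule and arrives at 27.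

## Further compounds

F1 | step 6 | racemic cis-1,8a-dimethyl-3,4-dihydronaphthalene-2,6(1H,8aH)-dione | C1=C[C@]2(C)[C@@H](C)C(=O)CCC2=CC1=O.C1=C[C@@]2(C)[C@H](C)C(=O)CCC2=CC1=O
F2 | step 6 | (1S,8aS)-1,8a-dimethyl-3,4-dihydronaphthalene-2,6(1H,8aH)-dione | C1=C[C@@]2(C)[C@H](C)C(=O)CCC2=CC1=O
F3 | step 9 | (1′R,7′S,8a′R)-7′-(2-hydroxypropan-2-yl)-1′,8a′-dimethyl-3′,4′,8′,8a′-tetrahydro-1′H-spiro[1,3-dioxolane-2,2′-naphthalen]-6′(7′H)-one | CC(C)(O)[C@@H]1C[C@]2(C)[C@@H](C)C3(OCCO3)CCC2=CC1=O
F4 | step 11 | (3R,4R,5S,7S,10S)-3-hydroxyeremophil-11-en-8-one | C=C(C)[C@@H]1C[C@]2(C)[C@@H](C)[C@H](O)CC[C@H]2CC1=O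
F5 | step 14 | (3R,4R,5R,7S,9S,10R)-3-{2-[bis(2,2,2-trifluoroethoxy)phosphoryl]propanoyloxy}-8-oxoeremophil-11-en-9-yl (2E)-3-methylpent-2-enoate | C=C(C)[C@@H]1C[C@]2(C)[C@@H](C)[C@H](OC(=O)C(C)P(=O)(OCC(F)(F)F)OCC(F)(F)F)CC[C@H]2[C@H](OC(=O)/C=C(\C)CC)C1=O
A1 | alternative 1 | 1,3,3-trimethoxy-5,6-dimethyl-2-vinylbicyclo[2.2.2]oct-5-en-2-ol (vinyl group syn to the ring alkene) | C=C[C@]1(O)C(OC)(OC)[C@H]2CC[C@]1(OC)C(C)=C2C
A2 | alternative 1 | cis-decalin with C8 ketone, C9 dimethyl ketal and C3 methyl enol ether | C1C[C@]2(C)C(C)=C(OC)CC[C@@H]2C(OC)(OC)C1=O
A3 | alternative 2 | (2E,6E)-farnesyl diphosphate | CC(C)=CCC/C(C)=C/CC/C(C)=C/COP(=O)(O)OP(=O)(O)O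
A4 | alternative 2 | (4S,4aR,6S)-aristolochene (eremophila-9,11-diene) | C=C(C)[C@@H]1C[C@]2(C)[C@@H](C)CCCC2=CC1
A5 | alternative 3 | ring B aldehyde with an (E)-2-(phenylsulfonyl)vinyl group on C5, 3-oxopropyl on C10, PMB ether on C9 and TBS ether on C8 | C=C(C)[C@@H]1C[C@](C)(/C=C/S(=O)(=O)c2ccccc2)[C@@H](CCC=O)[C@H](OCc2ccc(OC)cc2)[C@H]1O[Si](C)(C)C(C)(C)C
A6 | alternative 3 | trans-decalin C3 alcohol with a phenylsulfonylmethyl group on C4, PMB ether on C9 and TBS ether on C8 | C=C(C)[C@@H]1C[C@]2(C)[C@@H](CS(=O)(=O)c3ccccc3)[C@H](O)CC[C@H]2[C@H](OCc3ccc(OC)cc3)[C@H]1O[Si](C)(C)C(C)(C)C
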